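(The earlier runs and the new flask are simulated with made-up constants; noise was put on by code.)

common to all: substrate 39 mM

|  | coupling partner | remark | time |
|---|---|---|---|
| south-west | 37 mM | the very flask that is asked about, followed so far |  |
| flask | 37.0 mM |  | 15 d |

south-west run (percent of the substrate charged)

| time / d | intermediate / % | target / % |
|---|---|---|
| 0.833 | 53.1 | 1.2 |
| 1.04 | 57.7 | 1.0 |
| 1.67 | 64.8 | 3.6 |
| 2.50 | 68.0 | 6.0 |
| 3.00 | 68.1 | 8.2 |
| 5.00 | 66.0 | 13.7 |

(standard deviation of a reading: 0.5 percentage points)

- the best time, 15 d at the latest, for intermediate
- the amount of intermediate, in percent of the substrate charged, at that time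



At early times the flask looked close to the symmetric case, with 0.949 equivalents of coupling partner (c_partner 37.0 mM, c_substrate 39 mM), so I took equal charges as my zero. There the inverse of the substrate left rises straight with time. Reading what the run had not yet shown as intermediate or target as substrate, I had 45.7% at 0.833 d, hence a rate of 1.43 d⁻¹ in fractions of the charge.

The loss I read from the target. It rose from 3.6% at 1.67 d to 13.7% at 5.00 d, and per day, over the 68.1% of intermediate standing, that made 0.0445 d⁻¹. I call this the drain, a first-order rate constant.

Intermediate peaks where feed equals drain times intermediate, which on the symmetric scale meant 14.6% of substrate left, at 4.11 d.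

I doubted this at once. The run already read 66.0% of intermediate at 5.00 d, below its earlier readings, and the unshown share there was 20.3%, more than the 12.3% of my zero. So I dropped that time and went back to the readings: 68.0% and 68.1% differ by less than the scatter of 0.5 percentage points. I committed to about 3.00 d and just over 68.1%.

The forecast said 2.8 d and 68.4%, holding that “intermediate peaks where formation matches loss”.

The flask gave 68.6% at 3.21 d, under this scheme:

    substrate + coupling partner → intermediate + by-product (k = 1.70 L mol⁻¹ h⁻¹)
    intermediate → target (k = 0.00190 h⁻¹)
    substrate + by-product → side product (k = 0.280 L mol⁻¹ h⁻¹)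

It held 68.1% at 2.57 d and 68.1% at 4.01 d. Carrying the drain on from 61.1% at 7.50 d, with substrate at 1.95%, gives 43.8% at 15 d, and the flask held 44.1%. In the neighbour flask charged with 92 mM of coupling partner, substrate stood at 0% at the end, and intermediate plus target came to 95.7%. That sum, run through the drain for 15 d as if it had stood from the start, gives 49.1%, and that neighbour flask held 49.0%.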